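## Retrosynthetic overview

1. 17 ⇐ 16 by removal of two triethylsilyl (TES) groups; 16 ⇐ C7–C8 bond: lithium dienolate of the east pyranone 7 (ring B) + aldehyde 14 (ring A), an anti/Felkin vinylogous aldol.
2. 14 ⇐ enal 12 + propanal enolsilane 13 (C5–C6 bond, catalytic anti single aldolization); 12 ⇐ allylic transposition/oxidation of the methacrolein adduct 10.
3. 7 (C2′, C3′) and 10 (C2) ⇐ one new confined-acid vinylogous Mukaiyama aldol of the pyranylidene silyl ether 5 with propanal or methacrolein, run with mirror-image catalysts.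
4. 5 ⇐ 2,6-diethyl-3,5-dimethylpyran-4-one 3 ⇐ 3-pentanone + propionic acid.
5. Ring order: the pyranone ring is built once (step 1); one batch of 3 becomes both ring A and ring B, and no ring is formed afterwards.

## Assumptions and notation

- Target read from the SMILES as (2S,3E,5S,6S,7S,8S) in the non-3-en-2-yl chain (C2 on ring A, C8 on ring B) and (2′R,3′R) in the pentan-2-yl chain on ring B; anti at C2′/C3′, anti-syn-anti along C5–C8.
- Pyranone 3 is made rather than bought, so that every starting material is a catalogue chemical.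
- cat A = imidodiphosphorimidate (IDPi) Brønsted acid HN[P(=NSO2CF3)(O2C20H10Ar2)]2, each O2C20H10Ar2 a 3,3′-diaryl-1,1′-binaphthalene-2,2′-diolate with Ar = 3,5-(CF3)2C6H3; cat B = the (S,S)-IDPi acid with inner C6F5SO2 groups and Ar = 4-tBuC6H4.
- Which enantiomer and which aryl groups of this acid family deliver the drawn configurations must be fixed by screening; the labels denote the acid that does.
- TES = triethylsilyl.

## Route

Step 1
Reactants: 1 3-pentanone; 2 propionic acid (2 equiv)
Product: 3 2,6-diethyl-3,5-dimethyl-4H-pyran-4-one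
Conditions: polyphosphoric acid, 95 °C, 6 h; ice-water, CH2Cl2 extraction, distillation
Reagents that add atoms: none
Why: Known polyphosphoric-acid double α-acylation of the ketone and cyclodehydration of the resulting 1,3,5-triketone gives the symmetrical γ-pyrone used for both rings; no stereocentre.

Step 2
Reactants: 3 2,6-diethyl-3,5-dimethyl-4H-pyran-4-one
Product: 5 triethyl{[(2Z)-6-ethyl-2-ethylidene-3,5-dimethyl-2H-pyran-4-yl]oxy}silane, via silyloxypyrylium triflate 4 (not isolated)
Conditions: Et3SiOTf (1.1 equiv), iPr2NEt (1.3 equiv), CH2Cl2, −20 → 0 °C; pentane, filtration under argon, used crude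
Reagents that add atoms: triethylsilyl trifluoromethanesulfonate, CC[Si](CC)(CC)OS(=O)(=O)C(F)(F)F
Why: Soft enolization: O-silylation of the basic pyranone carbonyl gives a 4-silyloxypyrylium salt whose 2-CH2 is acidic enough for the amine, so only the O-silylated anhydrobase forms; A(1,3) strain with the C3 methyl puts the ethylidene methyl syn to the ring oxygen (Z).

Step 3
Reactants: 5 triethyl{[(2Z)-6-ethyl-2-ethylidene-3,5-dimethyl-2H-pyran-4-yl]oxy}silane (1.3 equiv); 6 propanal
Product: 7 2-ethyl-3,5-dimethyl-6-[(2R,3R)-3-(triethylsilyloxy)pentan-2-yl]-4H-pyran-4-one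
Conditions: cat A (3 mol %, the enantiomer that delivers 2′R,3′R), toluene, −60 °C, 24 h; aq. NaHCO3
Reagents that add atoms: none
Why: Proposed new method: silylium-type asymmetric counteranion-directed Mukaiyama catalysis extended to a γ-pyrone anhydrobase – 5 silylates the IDPi acid, and the ion pair [EtCH=O–SiEt3]+[IDPi]− is attacked by the exocyclic carbon of 5, the only site whose attack regenerates an aromatic 4-silyloxypyrylium, which passes Et3Si+ to the next aldehyde so that 7 leaves as its TES ether; the confined anion shields one aldehyde face, and a compact synclinal approach (nascent pyrylium next to the anion, ethyl turned away from the ring) should give the anti (2′R,3′R) pair; closest known reaction type: IDPi- or disulfonimide-catalysed (vinylogous) Mukaiyama aldol of silyl ketene acetals and silyl dienolates with aldehydes.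

Step 4
Reactants: 5 triethyl{[(2Z)-6-ethyl-2-ethylidene-3,5-dimethyl-2H-pyran-4-yl]oxy}silane (1.3 equiv); 8 methacrolein
Product: 10 2-ethyl-6-[(2S,3R)-3-hydroxy-4-methylpent-4-en-2-yl]-3,5-dimethyl-4H-pyran-4-one, via TES ether 9 (not isolated)
Conditions: cat A (3 mol %, handedness selected for the (2S,3R) adduct), toluene, −60 °C; then 1 M aq. HCl, THF, 0 °C
Reagents that add atoms: none
Why: Proposed new method: the same pyranylidene vinylogous Mukaiyama aldol as in step 3, run with the mirror-image acid and an α-branched enal that reacts 1,2 at the silylated carbonyl; the anti (2S,3R) adduct fixes C2 (S) next to ring A (the carbinol centre is erased in step 5), and dilute acid then cleaves the allylic TES ether; closest known reaction type as in step 3.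

Step 5
Reactants: 10 2-ethyl-6-[(2S,3R)-3-hydroxy-4-methylpent-4-en-2-yl]-3,5-dimethyl-4H-pyran-4-one
Product: 12 (2E,4S)-4-(6-ethyl-3,5-dimethyl-4-oxo-4H-pyran-2-yl)-2-methylpent-2-enal, via primary allylic alcohol 11 (not isolated)
Conditions: Ph3SiOReO3 (3 mol %), Et2O, 0 °C; then TEMPO (10 mol %), PhI(OAc)2 (1.2 equiv), CH2Cl2, 0 °C → rt
Reagents that add atoms: none
Why: Rhenium-oxo-catalysed 1,3-allylic transposition ([3,3] shift of the allyl perrhenate through a chair with the bulky C2 substituent equatorial) moves OH to the primary terminus and gives the E trisubstituted alkene; the TEMPO oxoammonium oxidation takes only the primary allylic alcohol and so drains the equilibrium, while C2 is untouched.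

Step 6
Reactants: 6 propanal
Product: 13 triethyl[(1Z)-prop-1-en-1-yloxy]silane
Conditions: Et3SiOTf (1.05 equiv), Et3N (1.3 equiv), Et2O, 0 °C → rt; pentane, filtration, distillation (Z-rich mixture, used as such)
Reagents that add atoms: triethylsilyl trifluoromethanesulfonate, CC[Si](CC)(CC)OS(=O)(=O)C(F)(F)F
Why: Standard silyl triflate/amine enol silylation of an aldehyde; no stereocentre.

Step 7
Reactants: 12 (2E,4S)-4-(6-ethyl-3,5-dimethyl-4-oxo-4H-pyran-2-yl)-2-methylpent-2-enal; 13 triethyl[(1Z)-prop-1-en-1-yloxy]silane (1.3 equiv)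
Product: 14 (2R,3S,4E,6S)-6-(6-ethyl-3,5-dimethyl-4-oxo-4H-pyran-2-yl)-2,4-dimethyl-3-(triethylsilyloxy)hept-4-enal
Conditions: cat B (3 mol %), toluene, −60 °C; aq. NaHCO3; the small surplus of 13 is removed unchanged in vacuo
Reagents that add atoms: none
Why: Known confined-acid (IDPi) Mukaiyama single aldolization of propanal enolsilanes, a 1:1 addition with silyl transfer in which every atom of 12 and of one molecule of 13 ends up in 14: catalyst-controlled anti 1,2-addition to the silylated enal sets C5 (S) and C6 of the target chain and delivers the β-oxygen already TES-protected, and the hindered α-branched product aldehyde does not react again.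

Step 8
Reactants: 7 2-ethyl-3,5-dimethyl-6-[(2R,3R)-3-(triethylsilyloxy)pentan-2-yl]-4H-pyran-4-one (1.2 equiv); 14 (2R,3S,4E,6S)-6-(6-ethyl-3,5-dimethyl-4-oxo-4H-pyran-2-yl)-2,4-dimethyl-3-(triethylsilyloxy)hept-4-enal
Product: 16 2-ethyl-6-[(2S,3E,5S,6S,7S,8S)-7-hydroxy-4,6-dimethyl-8-{3,5-dimethyl-4-oxo-6-[(2R,3R)-3-(triethylsilyloxy)pentan-2-yl]-4H-pyran-2-yl}-5-(triethylsilyloxy)non-3-en-2-yl]-3,5-dimethyl-4H-pyran-4-one, via lithium dienolate 15 (not isolated)
Conditions: LiN(SiMe3)2 (1.25 equiv), THF, −78 °C, 30 min; then 14, −78 °C, 1 h; AcOH/THF quench at −78 °C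
Reagents that add atoms: none
Why: Lateral lithiation of the unsubstituted ethyl group and vinylogous aldol addition: the extended lithium dienolate adds anti (the bulky aldehyde residue turns away from the ring) and on the Felkin face of the α-methyl aldehyde, the matched combination for an anti-selective nucleophile, setting C7 (S) and C8 (S).

Step 9
Reactants: 16 2-ethyl-6-[(2S,3E,5S,6S,7S,8S)-7-hydroxy-4,6-dimethyl-8-{3,5-dimethyl-4-oxo-6-[(2R,3R)-3-(triethylsilyloxy)pentan-2-yl]-4H-pyran-2-yl}-5-(triethylsilyloxy)non-3-en-2-yl]-3,5-dimethyl-4H-pyran-4-one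
Product: 17 2-ethyl-6-[(2S,3E,5S,6S,7S,8S)-5,7-dihydroxy-8-{6-[(2R,3R)-3-hydroxypentan-2-yl]-3,5-dimethyl-4-oxo-4H-pyran-2-yl}-4,6-dimethylnon-3-en-2-yl]-3,5-dimethyl-4H-pyran-4-one
Conditions: HF·pyridine, pyridine, THF, 0 °C → rt
Reagents that add atoms: none
Why: Fluoride cleavage of the two secondary TES ethers under buffered, non-basic conditions avoids retro-aldol and epimerization at C2 or C8; no stereocentre is touched.

## Compound list

1 | 3-pentanone | CCC(=O)CC | starting material
2 | propionic acid | CCC(=O)O | starting material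
3 | 2,6-diethyl-3,5-dimethyl-4H-pyran-4-one | CCc1oc(CC)c(C)c(=O)c1C | intermediate
4 | 2,6-diethyl-3,5-dimethyl-4-(triethylsilyloxy)pyrylium trifluoromethanesulfonate | CCc1[o+]c(CC)c(C)c(O[Si](CC)(CC)CC)c1C.[O-]S(=O)(=O)C(F)(F)F | intermediate
5 | triethyl{[(2Z)-6-ethyl-2-ethylidene-3,5-dimethyl-2H-pyran-4-yl]oxy}silane | C/C=C1\OC(CC)=C(C)C(O[Si](CC)(CC)CC)=C1C | intermediate
6 | propanal | CCC=O | starting material
7 | 2-ethyl-3,5-dimethyl-6-[(2R,3R)-3-(triethylsilyloxy)pentan-2-yl]-4H-pyran-4-one | CCc1oc([C@H](C)[C@H](O[Si](CC)(CC)CC)CC)c(C)c(=O)c1C | intermediate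
8 | methacrolein | CC(=C)C=O | starting material
9 | 2-ethyl-3,5-dimethyl-6-[(2S,3R)-4-methyl-3-(triethylsilyloxy)pent-4-en-2-yl]-4H-pyran-4-one | CCc1oc([C@@H](C)[C@@H](O[Si](CC)(CC)CC)C(C)=C)c(C)c(=O)c1C | intermediate
10 | 2-ethyl-6-[(2S,3R)-3-hydroxy-4-methylpent-4-en-2-yl]-3,5-dimethyl-4H-pyran-4-one | CCc1oc([C@@H](C)[C@@H](O)C(C)=C)c(C)c(=O)c1C | intermediate
11 | 2-ethyl-6-[(2S,3E)-5-hydroxy-4-methylpent-3-en-2-yl]-3,5-dimethyl-4H-pyran-4-one | CCc1oc([C@@H](C)/C=C(\C)CO)c(C)c(=O)c1C | intermediate
12 | (2E,4S)-4-(6-ethyl-3,5-dimethyl-4-oxo-4H-pyran-2-yl)-2-methylpent-2-enal | CCc1oc([C@@H](C)/C=C(\C)C=O)c(C)c(=O)c1C | intermediate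
13 | triethyl[(1Z)-prop-1-en-1-yloxy]silane | C/C=C\O[Si](CC)(CC)CC | intermediate
14 | (2R,3S,4E,6S)-6-(6-ethyl-3,5-dimethyl-4-oxo-4H-pyran-2-yl)-2,4-dimethyl-3-(triethylsilyloxy)hept-4-enal | CCc1oc([C@@H](C)/C=C(\C)[C@@H](O[Si](CC)(CC)CC)[C@@H](C)C=O)c(C)c(=O)c1C | intermediate
15 | lithium (2Z)-2-ethylidene-3,5-dimethyl-6-[(2R,3R)-3-(triethylsilyloxy)pentan-2-yl]-2H-pyran-4-olate | C/C=C1\OC([C@H](C)[C@H](O[Si](CC)(CC)CC)CC)=C(C)C([O-])=C1C.[Li+] | intermediate
16 | 2-ethyl-6-[(2S,3E,5S,6S,7S,8S)-7-hydroxy-4,6-dimethyl-8-{3,5-dimethyl-4-oxo-6-[(2R,3R)-3-(triethylsilyloxy)pentan-2-yl]-4H-pyran-2-yl}-5-(triethylsilyloxy)non-3-en-2-yl]-3,5-dimethyl-4H-pyran-4-one | CCc1oc([C@@H](C)/C=C(\C)[C@@H](O[Si](CC)(CC)CC)[C@@H](C)[C@H](O)[C@H](C)c2oc([C@H](C)[C@H](O[Si](CC)(CC)CC)CC)c(C)c(=O)c2C)c(C)c(=O)c1C | intermediate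
17 | 2-ethyl-6-[(2S,3E,5S,6S,7S,8S)-5,7-dihydroxy-8-{6-[(2R,3R)-3-hydroxypentan-2-yl]-3,5-dimethyl-4-oxo-4H-pyran-2-yl}-4,6-dimethylnon-3-en-2-yl]-3,5-dimethyl-4H-pyran-4-one | CCc1oc([C@@H](C)/C=C(\C)[C@@H](O)[C@@H](C)[C@H](O)[C@H](C)c2oc([C@H](C)[C@H](O)CC)c(C)c(=O)c2C)c(C)c(=O)c1C | target

## Step count and risks

Total steps: 9. Longest linear sequence: 7 steps (1, 2, 4, 5, 7, 8, 9); the east branch is 1, 2, 3 and joins at step 8.

Steps most likely to fail:

**Step 3 (new method).** The pyranone oxygen is a far better silyl acceptor than an aldehyde, so the 4-silyloxypyrylium ion pair may be a slow-turnover resting state. With a small aldehyde an open transition state may also prefer syn over anti. The fallback sets out from 3 and returns at 7, using known chemistry only. 3 is deprotonated at one ethyl group with LiN(SiMe3)2 in THF at −78 °C to the lithium dienolate F1, which adds to propanal 6 in the known lateral vinylogous aldol and is quenched with AcOH. After chromatographic removal of the syn pair, the racemic anti alcohol is the (2′R,3′R)-alcohol F2 together with its (2′S,3′S)-enantiomer F3. Burkholderia cepacia lipase and vinyl acetate in tBuOMe acylate the 3′R carbinol (ethyl as the medium group), giving the acetate F4 and leaving F3. F4 is separated, methanolysed (K2CO3, MeOH) back to F2, and silylated (Et3SiCl, imidazole, DMF) to 7.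

**Step 4 (new method, second use).** Besides the turnover issue, methacrolein could react 1,4, and the ee at C2 depends on both aldehyde-face control and the anti:syn ratio. The fallback sets out from 3 and returns at 10, again with known chemistry. The lithium dienolate F1 is generated as above and added to methacrolein 8 at −78 °C. After removal of the syn pair, the racemic anti alcohol is 10 together with its (2R,3S)-enantiomer F5. A Sharpless kinetic resolution (Ti(OiPr)4, L-(+)-diisopropyl tartrate, tBuOOH, 4 Å sieves, CH2Cl2, −20 °C, to about 55–60 % conversion) epoxidises F5 to the erythro epoxy alcohol F6 and leaves 10 in high ee. Secondary allylic alcohols with a 2-substituted terminal alkene are among the best substrates for this resolution.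

**Step 8 (fragment union).** The dienolate could instead transfer a proton from the acidic C2–H or the aldehyde α-position of 14, or give only modest Felkin/anti control. The fallback sets out from 7 and returns at 16. 7 is treated as in step 2 (Et3SiOTf, iPr2NEt, CH2Cl2) to pass through the silyloxypyrylium triflate F7 into the TES dienol ether F8. F8 is combined with 14 and BF3·OEt2 in CH2Cl2 at −78 °C in a vinylogous Mukaiyama aldol. No base is present, and in the open transition state the Felkin and 1,3-anti preferences of the anti-configured β-silyloxy aldehyde reinforce each other at C7. The bulky aldehyde residue turned away from the ring should keep C7/C8 anti, but this ratio must be checked.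

Further compounds

F1 | step 3 | lithium (2Z)-6-ethyl-2-ethylidene-3,5-dimethyl-2H-pyran-4-olate | C/C=C1\OC(CC)=C(C)C([O-])=C1C.[Li+]
F2 | step 3 | 2-ethyl-6-[(2R,3R)-3-hydroxypentan-2-yl]-3,5-dimethyl-4H-pyran-4-one | CCc1oc([C@H](C)[C@H](O)CC)c(C)c(=O)c1C
F3 | step 3 | 2-ethyl-6-[(2S,3S)-3-hydroxypentan-2-yl]-3,5-dimethyl-4H-pyran-4-one | CCc1oc([C@@H](C)[C@@H](O)CC)c(C)c(=O)c1C
F4 | step 3 | (2R,3R)-2-(6-ethyl-3,5-dimethyl-4-oxo-4H-pyran-2-yl)pentan-3-yl acetate | CCc1oc([C@H](C)[C@H](OC(C)=O)CC)c(C)c(=O)c1C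
F5 | step 4 | 2-ethyl-6-[(2R,3S)-3-hydroxy-4-methylpent-4-en-2-yl]-3,5-dimethyl-4H-pyran-4-one | CCc1oc([C@H](C)[C@H](O)C(C)=C)c(C)c(=O)c1C
F6 | step 4 | 2-ethyl-6-{(2R,3S)-3-hydroxy-3-[(2R)-2-methyloxiran-2-yl]propan-2-yl}-3,5-dimethyl-4H-pyran-4-one | CCc1oc([C@H](C)[C@H](O)[C@@]2(C)CO2)c(C)c(=O)c1C
F7 | step 8 | 2-ethyl-3,5-dimethyl-4-(triethylsilyloxy)-6-[(2R,3R)-3-(triethylsilyloxy)pentan-2-yl]pyrylium trifluoromethanesulfonate | CCc1[o+]c([C@H](C)[C@H](O[Si](CC)(CC)CC)CC)c(C)c(O[Si](CC)(CC)CC)c1C.[O-]S(=O)(=O)C(F)(F)F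
F8 | step 8 | triethyl{[(2Z)-2-ethylidene-3,5-dimethyl-6-[(2R,3R)-3-(triethylsilyloxy)pentan-2-yl]-2H-pyran-4-yl]oxy}silane | C/C=C1\OC([C@H](C)[C@H](O[Si](CC)(CC)CC)CC)=C(C)C(O[Si](CC)(CC)CC)=C1C
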